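The target (2S,3S,4S,5S) has a C2 axis through O1 and the C3–C4 bond, and each aryl is cis to the CH2OH on the adjacent ring carbon (C2/C3, C5/C4), the less stable arrangement. The aryl–C2 bond is therefore made last, by aryl transfer from silicon: both CH2O oxygens carry aryl(dimethyl)silyl tethers, and ionisation of a 2-acetoxy-5-menthyloxyoxolane gives oxocarbenium ions that are attacked by the ipso carbon of the tethered arene on the face of its own arm. One flask forms both aryl–C bonds and both benzylic stereocentres; the second transfer joins the remaining aryl to the oxolane that already bears the first. The precursor carries its aryls on silicon.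

Key step: step 7

Remark: in the names below Ar = 4-(benzyloxy)-3-methoxyphenyl and Men = (1R,2S,5R)-5-methyl-2-(propan-2-yl)cyclohexyl (from (−)-menthol); oxolane atoms keep the target numbering (O1, C2 to C5). The acetal centres (C2 of 13, C5 of 6 to 14) are temporary and are planarised in step 7.

Step 1
Reactants: 1 1-(benzyloxy)-4-bromo-2-methoxybenzene
Product: 3 [4-(benzyloxy)-3-methoxyphenyl]chlorodimethylsilane, via aryllithium 2 (not isolated)
Conditions: n-BuLi, THF, −78 °C; cannulated into Me2SiCl2 (4 equiv), THF, −78 °C → rt; volatiles removed, pentane, filtration under Ar, Kugelrohr distillation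
Reagents that add atoms: dichlorodimethylsilane C[Si](C)(Cl)Cl
Why: Bromine–lithium exchange gives the aryllithium at the carbon para to the benzyloxy group, and inverse addition to excess Me2SiCl2 (nucleophilic substitution at silicon) should stop at monoarylation, so silicon sits on exactly the ring carbon that later bonds to the oxolane.

Step 2
Reactants: 4 5-hydroxyfuran-2(5H)-one (racemic); 5 (−)-menthol
Product: 6 (5R)-5-(Men-oxy)furan-2(5H)-one
Conditions: CSA (cat.), PhMe, reflux, Dean–Stark; crystallisation from light petroleum, −20 °C; mother liquor re-equilibrated with CSA and recrystallised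
Reagents that add atoms: none
Why: Acid-catalysed acetalisation of the hemiacylal gives both C5 epimers, which interconvert under the acid while the (5R) epimer is the one expected to crystallise, so the mixture should be funnelled into the single diastereomer that controls all later stereocentres.

Step 3
Reactants: 6 (5R)-5-(Men-oxy)furan-2(5H)-one
Product: 7 (4S,5R)-4-(hydroxymethyl)-5-(Men-oxy)oxolan-2-one
Conditions: Ph2CO (0.3 equiv), MeOH (degassed), hν (350 nm, Pyrex), rt
Reagents that add atoms: methanol CO
Why: Triplet benzophenone abstracts a hydrogen atom from methanol and the nucleophilic hydroxymethyl radical adds to the β-carbon of the butenolide (Giese-type radical conjugate addition) on the face opposite the menthyloxy group, which should set C4 as S.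

Step 4
Reactants: 7 (4S,5R)-4-(hydroxymethyl)-5-(Men-oxy)oxolan-2-one; 3 [4-(benzyloxy)-3-methoxyphenyl]chlorodimethylsilane
Product: 8 (4S,5R)-4-({[Ar(dimethyl)silyl]oxy}methyl)-5-(Men-oxy)oxolan-2-one
Conditions: imidazole, CH2Cl2, 0 °C → rt; chromatography on Et3N-deactivated silica
Reagents that add atoms: none
Why: Imidazole-mediated O-silylation of the primary alcohol installs the first aryl-bearing silicon tether and also masks the hydroxyl, which as an alkoxide could attack the lactone carbonyl in the next step.

Step 5
Reactants: 8 (4S,5R)-4-({[Ar(dimethyl)silyl]oxy}methyl)-5-(Men-oxy)oxolan-2-one; 3 [4-(benzyloxy)-3-methoxyphenyl]chlorodimethylsilane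
Product: 11 (3S,4S,5R)-3,4-bis({[Ar(dimethyl)silyl]oxy}methyl)-5-(Men-oxy)oxolan-2-one, via lithium enolate 9 (not isolated), via lithium alkoxide 10 (not isolated)
Conditions: LiN(iPr)2, THF, −78 °C; monomeric HCHO (THF solution from cracked paraformaldehyde), −78 °C, excess purged; then 3, DMAP (cat.), −78 → 0 °C
Reagents that add atoms: formaldehyde C=O
Why: Kinetic deprotonation gives the lactone enolate, whose aldol addition to formaldehyde (hydroxymethylation) should occur anti to the adjacent C4 arm and so set C3 as S (3,4-trans), and the resulting lithium alkoxide is silylated in the same flask by 3 to give the second tether.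

Step 6
Reactants: 11 (3S,4S,5R)-3,4-bis({[Ar(dimethyl)silyl]oxy}methyl)-5-(Men-oxy)oxolan-2-one
Product: 13 (3S,4S,5R)-3,4-bis({[Ar(dimethyl)silyl]oxy}methyl)-5-(Men-oxy)oxolan-2-yl acetate (both C2 epimers), via aluminium lactolate 12 (not isolated)
Conditions: iBu2AlH, CH2Cl2, −78 °C; then pyridine, DMAP, Ac2O, −78 → −20 °C; aq. NH4Cl/potassium sodium tartrate
Reagents that add atoms: acetic anhydride CC(=O)OC(C)=O
Why: Hydride addition to the lactone at −78 °C should stop at the tetrahedral aluminium lactolate, which is acylated in situ (one-pot reductive acetylation) so that the anomeric acetate forms without acid and without a free lactol, and the new C2 centre needs no control because it is ionised in step 7.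

Step 7
Reactants: 13 (3S,4S,5R)-3,4-bis({[Ar(dimethyl)silyl]oxy}methyl)-5-(Men-oxy)oxolan-2-yl acetate
Product: 16 [(2S,3S,4S,5S)-2,5-bis[4-(benzyloxy)-3-methoxyphenyl]oxolane-3,4-diyl]dimethanol, via monoarylated silyl triflate 14 (not isolated), via diarylated bis(silyl triflate) 15 (not isolated)
Conditions: Me3SiOTf (2.5 equiv), 2,6-di-tert-butyl-4-methylpyridine, 4 Å MS, CH2Cl2 (0.01 M), −78 → −40 °C; then Et3N, MeOH, −40 °C → rt; PPTS (cat.), MeOH, rt
Reagents that add atoms: none
Why: Me3SiOTf ionises the anomeric acetate to the cyclic oxocarbenium ion at C2, the silicon-bearing ipso carbon of the arene on the C3 arm (para to OBn, activated further by the β-silicon effect) attacks it, and loss of silicon to triflate rearomatises to give 14; the menthyl acetal at C5 is then ionised and the arm on C4 delivers its aryl in the same way to give 15, which methanolysis frees from its silyl residues. The closest known reaction type is the Lewis-acid-promoted intramolecular ipso-Friedel–Crafts C-arylation of glycosyl oxocarbenium ions by an arene held on a temporary silicon tether, the aromatic counterpart of the intramolecular Hosomi–Sakurai reaction. No ring of the product is closed: each C–C bond forms through a transient six-membered 1-oxa-2-sila ring (6-exo-trig ipso attack to a spiro cyclohexadienyl cation cis-fused to the oxolane) that is reopened by C–Si cleavage, and because silicon rather than a proton is expelled the medium stays aprotic. The new stereocentres C2 and C5 are controlled by C3 and C4 respectively, since a six-membered cycle can span only the face of the planar cation that carries its own CH2O arm; each aryl should therefore end cis to the neighbouring CH2OH, and as the two arms are trans the aryls end 2,5-trans. Both C2 epimers of the acetate and the menthyl acetal centre converge on one product, so the step is stereoconvergent. The selectivities needed are ipso over ortho attack (para-OBn, the β-silicon effect and a six- rather than seven-membered cycle), delivery from the adjacent rather than the remote arm (fused six-membered versus bridged seven-membered transition state) and exocyclic rather than ring C–O cleavage of the menthyl acetal, while the hindered pyridine prevents protodesilylation.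

Step 8
Reactants: 16 [(2S,3S,4S,5S)-2,5-bis[4-(benzyloxy)-3-methoxyphenyl]oxolane-3,4-diyl]dimethanol
Product: 17 [(2S,3S,4S,5S)-2,5-bis(4-hydroxy-3-methoxyphenyl)oxolane-3,4-diyl]dimethanol (Eduesmine)
Conditions: H2 (1 atm), 10% Pd/C, EtOAc/EtOH, rt, stopped at full debenzylation
Reagents that add atoms: none
Why: Hydrogenolysis of the two aryl benzyl ethers over palladium on carbon under neutral conditions should be much faster than cleavage of the dialkyl benzylic C–O bonds of the oxolane, so the phenols are freed without touching the four stereocentres.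

Compound list
1 | 1-(benzyloxy)-4-bromo-2-methoxybenzene | COc1cc(Br)ccc1OCc1ccccc1 | starting material
2 | [4-(benzyloxy)-3-methoxyphenyl]lithium (formed in the flask) | COc1cc([Li])ccc1OCc1ccccc1 | intermediate
3 | [4-(benzyloxy)-3-methoxyphenyl]chlorodimethylsilane | COc1cc([Si](C)(C)Cl)ccc1OCc1ccccc1 | intermediate
4 | 5-hydroxyfuran-2(5H)-one (racemic) | O=C1C=CC(O)O1 | starting material
5 | (−)-menthol, (1R,2S,5R)-5-methyl-2-(propan-2-yl)cyclohexan-1-ol | CC(C)[C@@H]1CC[C@@H](C)C[C@H]1O | starting material
6 | (5R)-5-(Men-oxy)furan-2(5H)-one | O=C1C=C[C@H](O[C@@H]2C[C@H](C)CC[C@H]2C(C)C)O1 | intermediate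
7 | (4S,5R)-4-(hydroxymethyl)-5-(Men-oxy)oxolan-2-one | O=C1C[C@@H](CO)[C@H](O[C@@H]2C[C@H](C)CC[C@H]2C(C)C)O1 | intermediate
8 | (4S,5R)-4-({[Ar(dimethyl)silyl]oxy}methyl)-5-(Men-oxy)oxolan-2-one | O=C1C[C@@H](CO[Si](C)(C)c2ccc(OCc3ccccc3)c(OC)c2)[C@H](O[C@@H]4C[C@H](C)CC[C@H]4C(C)C)O1 | intermediate
9 | lithium enolate of 8 (formed in the flask) | [Li]OC1=C[C@@H](CO[Si](C)(C)c2ccc(OCc3ccccc3)c(OC)c2)[C@H](O[C@@H]4C[C@H](C)CC[C@H]4C(C)C)O1 | intermediate
10 | lithium alkoxide of (3S,4S,5R)-3-(hydroxymethyl)-4-({[Ar(dimethyl)silyl]oxy}methyl)-5-(Men-oxy)oxolan-2-one (formed in the flask) | O=C1[C@H](CO[Li])[C@@H](CO[Si](C)(C)c2ccc(OCc3ccccc3)c(OC)c2)[C@H](O[C@@H]4C[C@H](C)CC[C@H]4C(C)C)O1 | intermediate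
11 | (3S,4S,5R)-3,4-bis({[Ar(dimethyl)silyl]oxy}methyl)-5-(Men-oxy)oxolan-2-one | O=C1[C@H](CO[Si](C)(C)c2ccc(OCc3ccccc3)c(OC)c2)[C@@H](CO[Si](C)(C)c2ccc(OCc3ccccc3)c(OC)c2)[C@H](O[C@@H]4C[C@H](C)CC[C@H]4C(C)C)O1 | intermediate
12 | diisobutylaluminium lactolate of 11 (formed in the flask, both C2 epimers) | CC(C)C[Al](CC(C)C)OC1[C@H](CO[Si](C)(C)c2ccc(OCc3ccccc3)c(OC)c2)[C@@H](CO[Si](C)(C)c2ccc(OCc3ccccc3)c(OC)c2)[C@H](O[C@@H]4C[C@H](C)CC[C@H]4C(C)C)O1 | intermediate
13 | (3S,4S,5R)-3,4-bis({[Ar(dimethyl)silyl]oxy}methyl)-5-(Men-oxy)oxolan-2-yl acetate (both C2 epimers) | CC(=O)OC1[C@H](CO[Si](C)(C)c2ccc(OCc3ccccc3)c(OC)c2)[C@@H](CO[Si](C)(C)c2ccc(OCc3ccccc3)c(OC)c2)[C@H](O[C@@H]4C[C@H](C)CC[C@H]4C(C)C)O1 | intermediate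
14 | (2S,3S,4S,5R)-2-Ar-oxolane with 5-Men-oxy, 4-CH2O–SiMe2Ar and 3-CH2O–SiMe2OTf (formed in the flask) | COc1cc([C@H]2O[C@@H](O[C@@H]3C[C@H](C)CC[C@H]3C(C)C)[C@H](CO[Si](C)(C)c3ccc(OCc4ccccc4)c(OC)c3)[C@H]2CO[Si](C)(C)OS(=O)(=O)C(F)(F)F)ccc1OCc1ccccc1 | intermediate
15 | (2S,3S,4S,5S)-2,5-di-Ar-oxolane with 3,4-bis(CH2O–SiMe2OTf) (formed in the flask) | COc1cc([C@H]2O[C@H](c3ccc(OCc4ccccc4)c(OC)c3)[C@H](CO[Si](C)(C)OS(=O)(=O)C(F)(F)F)[C@H]2CO[Si](C)(C)OS(=O)(=O)C(F)(F)F)ccc1OCc1ccccc1 | intermediate
16 | [(2S,3S,4S,5S)-2,5-bis[4-(benzyloxy)-3-methoxyphenyl]oxolane-3,4-diyl]dimethanol | COc1cc([C@H]2O[C@H](c3ccc(OCc4ccccc4)c(OC)c3)[C@H](CO)[C@H]2CO)ccc1OCc1ccccc1 | intermediate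
17 | [(2S,3S,4S,5S)-2,5-bis(4-hydroxy-3-methoxyphenyl)oxolane-3,4-diyl]dimethanol (Eduesmine) | COc1cc([C@H]2O[C@H](c3ccc(O)c(OC)c3)[C@H](CO)[C@H]2CO)ccc1O | target

Total step count: 8. Longest linear sequence: 7 steps (steps 2 to 8, from 4); step 1 is a one-step side branch that feeds steps 4 and 5.

Steps most likely to fail

1. Step 7. Several processes could defeat it. The aryl–silicon bonds could be protodesilylated by traces of TfOH before the acetals ionise. After the first transfer the menthyl acetal could open at the ring C–O bond, giving an open-chain oxocarbenium ion that is arylated without the ring. The second aryl could be delivered through the remote arm, or the cis benzylic ethers could epimerise under the Lewis acid once formed.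

2. Step 5. Formaldehyde could oligomerise or be lost by retro-aldol. A second hydroxymethylation, dehydration to the α-methylene lactone, or silylation of hemiformal alkoxides would also divert material. The fallback replaces the aldol by an alkylation. It sets out from 8: the lithium enolate is alkylated with 4-methoxybenzyl chloromethyl ether (THF, −78 °C), anti to the C4 arm, to give the ether F1. Oxidative removal of the 4-methoxybenzyl group with DDQ (CH2Cl2/pH 7 buffer) gives the alcohol F2. Silylation with 3 and imidazole returns the route to 11.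

3. Step 3. The excited sensitiser could abstract hydrogen from the menthyl group or from the product. Pinacol coupling of the ketyl radical could outpace addition, and telomerisation of the adduct radical could consume the butenolide. The fallback replaces the radical addition by a polar conjugate addition of a masked hydroxymethyl group. It sets out from 6: (iPrO)Me2SiCH2MgCl with CuBr·SMe2 (cat.) and Me3SiCl (THF, −78 °C) should add trans to the menthyloxy group to give the silane F3. Tamao oxidation (H2O2, KF, KHCO3, THF/MeOH) converts the C–Si bond into C–OH with retention and returns the route to 7.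

Further compounds
F1 | step 5 | (3S,4S,5R)-3-{[(4-methoxybenzyl)oxy]methyl}-4-({[Ar(dimethyl)silyl]oxy}methyl)-5-(Men-oxy)oxolan-2-one | O=C1[C@H](COCc2ccc(OC)cc2)[C@@H](CO[Si](C)(C)c2ccc(OCc3ccccc3)c(OC)c2)[C@H](O[C@@H]4C[C@H](C)CC[C@H]4C(C)C)O1
F2 | step 5 | (3S,4S,5R)-3-(hydroxymethyl)-4-({[Ar(dimethyl)silyl]oxy}methyl)-5-(Men-oxy)oxolan-2-one | O=C1[C@H](CO)[C@@H](CO[Si](C)(C)c2ccc(OCc3ccccc3)c(OC)c2)[C@H](O[C@@H]4C[C@H](C)CC[C@H]4C(C)C)O1
F3 | step 3 | (4R,5R)-4-{[dimethyl(propan-2-yloxy)silyl]methyl}-5-(Men-oxy)oxolan-2-one | O=C1C[C@@H](C[Si](C)(C)OC(C)C)[C@H](O[C@@H]2C[C@H](C)CC[C@H]2C(C)C)O1
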